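The C1–C8 bond of the bicyclo[3.3.1]nonane is the disconnection. Before the C1 prenyl and C3 aroyl groups are added, ring A (C1–C5, C9) is locally symmetric about prochiral C5, and the C6–C7–C8 bridge with its C8 methyl and 4-methylpent-3-enyl groups is a 2,3-epoxynerol unit. A silyl-triflate-triggered epoxide opening lets one of two diastereotopic enol ethers of a 6,6-disubstituted 1,5-dimethoxycyclohexa-1,4-diene attack the tertiary epoxide carbon. This closes ring B, fixes C1, C5 and C8 from one Sharpless epoxide and stores C9 as a ketal bridged to the C7 oxygen. C7 is reset later by exo-face hydroboration, and the catechol ketone is added last.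

Key step: step 5

Remark on numbering and assumptions: C1 and C5 are the bridgeheads (C1 next to C8), C9 is the one-carbon bridge, C2–C3–C4 and C6–C7–C8 are the two three-carbon bridges. "Exo" is the face of ring B turned away from the C2–C3–C4 bridge. In every bicyclic compound the C8 side chain is axial on chair ring B (syn to C9) and the C8 methyl is equatorial. 1,5-Dimethoxycyclohexa-1,4-diene is taken as purchasable. The target is drawn as one enol tautomer of the 2,4-diketone.

Step 1
Reactants: 1 nerol, (2Z)-3,7-dimethylocta-2,6-dien-1-ol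
Product: 2 (2R,3S)-2,3-epoxynerol, [(2R,3S)-3-methyl-3-(4-methylpent-3-enyl)oxiran-2-yl]methanol
Conditions: Ti(OiPr)4 (cat.), D-(−)-diethyl tartrate (cat.), t-BuOOH, 4 Å MS, CH2Cl2, −20 °C
Reagents that add atoms: tert-butyl hydroperoxide, CC(C)(C)OO
Why: Sharpless asymmetric epoxidation, in which the titanium tartrate complex binds the allylic hydroxyl and the D-(−)-tartrate delivers oxygen to the alkene face that makes C2 R (C3 is then S because the alkene is Z), while the remote 6,7-alkene has no directing hydroxyl and should stay untouched.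

Step 2
Reactants: 2 (2R,3S)-2,3-epoxynerol
Product: 4 (2S,3S)-1-bromo-2,3-epoxy-3,7-dimethyloct-6-ene, via epoxyneryl mesylate 3 (not isolated)
Conditions: MsCl, Et3N, CH2Cl2, −10 °C; then LiBr, THF, 0 °C to rt
Reagents that add atoms: lithium bromide, [Li+].[Br-]
Why: Sulfonylation followed by SN2 displacement at the primary carbon, which touches neither stereocentre (the C2 descriptor changes from R to S only because CH2Br now outranks C3) and is faster than bromide opening of the epoxide at this temperature.

Step 3
Reactants: 5 1,5-dimethoxycyclohexa-1,4-diene; 6 prenyl bromide, 1-bromo-3-methylbut-2-ene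
Product: 8 1,5-dimethoxy-6-(3-methylbut-2-enyl)cyclohexa-1,4-diene, via 6-lithio diene 7 (not isolated)
Conditions: t-BuLi, THF, −78 °C; then 6, −78 °C to 0 °C
Reagents that add atoms: none
Why: Deprotonation of the CH2 flanked by the two methoxy-bearing alkene carbons gives a pentadienyl anion with the methoxy groups at its nodal positions, and C-alkylation at the central carbon (alkylation of a Birch-type bis-enol ether) restores the skipped diene.

Step 4
Reactants: 8 1,5-dimethoxy-6-(3-methylbut-2-enyl)cyclohexa-1,4-diene; 4 (2S,3S)-1-bromo-2,3-epoxy-3,7-dimethyloct-6-ene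
Product: 10 1,5-dimethoxy-6-(3-methylbut-2-enyl)-6-{[(2R,3S)-3-methyl-3-(4-methylpent-3-enyl)oxiran-2-yl]methyl}cyclohexa-1,4-diene, via lithiated prenyl diene 9 (not isolated)
Conditions: s-BuLi, THF, −78 °C; then 4, −78 °C to −30 °C
Reagents that add atoms: none
Why: A second deprotonation at the same carbon and SN2 alkylation by the primary bromide, which is activated by the adjacent epoxide and reacts faster than the epoxide itself at low temperature; this creates the quaternary, prochiral C5 with two diastereotopic enol ethers and leaves both epoxide stereocentres untouched.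

Step 5
Reactants: 10 the epoxide-bearing bis-enol ether
Product: 12 4,9-dimethoxy-8-methyl-8-(4-methylpent-3-enyl)-5-(3-methylbut-2-enyl)-7,9-epoxybicyclo[3.3.1]non-3-ene (C7–O–C9 bridge on the exo face, C1–H), via ring-B oxocarbenium triflate 11 (not isolated)
Conditions: TMSOTf (cat.), 2,6-lutidine, CH2Cl2, −78 °C
Reagents that add atoms: none
Why: The silyl triflate binds the epoxide oxygen and the β-carbon of one enol ether (C1) attacks the tertiary carbon C8 anti to the breaking C8–O bond, giving oxocarbenium 11, whose C9 is then captured by the C7 silyloxy oxygen with return of the silyl group to the catalyst. The closest known reaction is the silyl-triflate-promoted epoxide-opening cyclisation of 6,6-disubstituted 1,5-dimethoxycyclohexa-1,4-dienes that carry an E-configured trisubstituted epoxide. Ring B (C9, C1, C8, C7, C6, C5) closes in the 6-endo mode at the epoxide through a chair with the C7–O bond equatorial, and the oxolane C9–O–C7 closes 5-exo onto the oxocarbenium after ring B flips to a boat, which gives a 7-oxabicyclo[2.2.1]heptane ketal. C8 comes from the epoxide by inversion and the Z geometry places its side chain axial and its methyl equatorial, C7 keeps the epoxide configuration, C1 and C5 follow because the fixed sign of the C6–C7–C8–C1 torsion lets only one of the two diastereotopic enol ethers reach C8 through a chair, and C9 is dictated by the bridge. The step needs attack at C8 over C7 and one enol ether over the other: the first is secured by the cation-stabilising tertiary centre, the second by the epoxide configuration acting on the prochiral quaternary C5. The lutidine keeps the medium free of acid so that both enol ethers and the ketal should survive.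

Step 6
Reactants: 12 the bridged ketal enol ether
Product: 13 4,9-dimethoxy-8-methyl-8-(4-methylpent-3-enyl)-5-(3-methylbut-2-enyl)-7,9-epoxybicyclo[3.3.1]non-3-en-2-one
Conditions: PhI(OAc)2, t-BuOOH, Cs2CO3 (0.5 equiv), EtOAc, −78 °C to −20 °C
Reagents that add atoms: tert-butyl hydroperoxide, CC(C)(C)OO
Why: Radical allylic oxidation by tert-butylperoxy radicals, in which the C2 hydrogens are abstracted fastest because the resulting radical is allylic to the electron-rich enol ether, and the allylic peroxide collapses under base to the enone, a vinylogous ester that is more robust than the enol ether it replaces.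

Step 7
Reactants: 13 the ketal enone
Product: 15 7-exo-hydroxy-4-methoxy-8-methyl-8-(4-methylpent-3-enyl)-5-(3-methylbut-2-enyl)bicyclo[3.3.1]non-3-ene-2,9-dione, via C7 dimethylborinate 14 (not isolated)
Conditions: Me2BBr, CH2Cl2, −78 °C; then aq. NaHCO3
Reagents that add atoms: none
Why: Lewis-acid ketal cleavage with bromodimethylborane, in which boron binds the strained bridging oxygen, the C9–O bridge bond breaks to the methoxy-oxocarbenium and bromide removes its methyl group to give the C9 ketone, while the low temperature should spare the vinylogous ester and the trisubstituted alkenes and hydrolysis of the borinate frees the exo C7 alcohol.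

Step 8
Reactants: 15 the hydroxy diketone
Product: 16 the 7-exo triethylsilyl ether of 15
Conditions: Et3SiOTf, 2,6-lutidine, CH2Cl2, −78 °C to 0 °C
Reagents that add atoms: triethylsilyl triflate, CC[Si](CC)(CC)OS(=O)(=O)C(F)(F)F
Why: Silyl triflate silylation of the hindered secondary alcohol, which is needed because a free C7 alkoxide under the following amide-base steps could add to C9 and open the 1,3-diketone.

Step 9
Reactants: 16 the triethylsilyl ether
Product: 18 the 3-trimethylsilyl derivative of 16, via C3-lithio enone 17 (not isolated)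
Conditions: lithium 2,2,6,6-tetramethylpiperidide, THF, −78 °C; then Me3SiCl
Reagents that add atoms: chlorotrimethylsilane, C[Si](C)(C)Cl
Why: Kinetic α-lithiation of the vinylogous ester at the vinylic C3–H followed by C-silylation, which blocks C3 so that the next base can only reach the bridgehead.

Step 10
Reactants: 18 the C3-blocked enone; 6 prenyl bromide
Product: 20 the 1-(3-methylbut-2-enyl) derivative of 18, via C1 bridgehead lithium compound 19 (not isolated)
Conditions: lithium 2,2,6,6-tetramethylpiperidide, THF, −78 °C to −40 °C; then 6, −78 °C to 0 °C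
Reagents that add atoms: none
Why: Bridgehead lithiation and alkylation, in which the C1–H between the C2 and C9 carbonyls gives a pyramidal carbanion stabilised inductively by both, SN2 attack on the allylic bromide forms the quaternary centre, and the configuration at C1 is locked by the bicycle.

Step 11
Reactants: 20 the doubly silylated diprenyl compound
Product: 21 7-exo-hydroxy-4-methoxy-8-methyl-8-(4-methylpent-3-enyl)-1,5-bis(3-methylbut-2-enyl)bicyclo[3.3.1]non-3-ene-2,9-dione
Conditions: Bu4NF, AcOH, THF, 0 °C to rt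
Reagents that add atoms: none
Why: Fluoride-induced cleavage of the O–Si bond and of the carbonyl-activated vinyl C–Si bond in one operation, with acetic acid keeping the C7 hydroxyl protonated so that it should not add to C9 and trigger retro-Claisen opening of the non-enolisable 1,3-diketone.

Step 12
Reactants: 21 the C7 alcohol
Product: 22 4-methoxy-8-methyl-8-(4-methylpent-3-enyl)-1,5-bis(3-methylbut-2-enyl)bicyclo[3.3.1]non-3-ene-2,7,9-trione
Conditions: Dess–Martin periodinane, CH2Cl2, rt
Reagents that add atoms: none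
Why: Dess–Martin oxidation of a hindered secondary alcohol under neutral conditions, which removes the C7 oxygen stereocentre and leaves the alkenes and the vinylogous ester alone.

Step 13
Reactants: 22 the 7-ketone
Product: 23 4-methoxy-8-methyl-7-methylidene-8-(4-methylpent-3-enyl)-1,5-bis(3-methylbut-2-enyl)bicyclo[3.3.1]non-3-ene-2,9-dione
Conditions: Ph3PCH3Br, KN(SiMe3)2, THF, 0 °C; then 22, rt to 60 °C
Reagents that add atoms: methyltriphenylphosphonium bromide, C[P+](c1ccccc1)(c1ccccc1)c1ccccc1.[Br-]
Why: Wittig methylenation, selective because C7 is the only ordinary ketone with an open face (C9 lies between two quaternary bridgeheads and C2 is a vinylogous ester), and reversible enolisation towards C6 is harmless since C5 is quaternary.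

Step 14
Reactants: 23 the 7-methylidene compound; 24 1-bromo-2-methylprop-1-ene
Product: 26 4-methoxy-8-methyl-8-(4-methylpent-3-enyl)-1,5,7-tris(3-methylbut-2-enyl)bicyclo[3.3.1]non-3-ene-2,9-dione with the C7 prenyl endo, via B-alkyl-9-BBN borane 25 (not isolated)
Conditions: 9-BBN dimer, THF, 0 °C to 40 °C; then 24, PdCl2(dppf) (cat.), AsPh3 (cat.), Cs2CO3, DMF/H2O, rt to 50 °C
Reagents that add atoms: none
Why: Hydroboration followed by B-alkyl Suzuki–Miyaura coupling, in which 9-BBN adds only to the 1,1-disubstituted alkene (boron to the CH2 terminus) and delivers hydrogen to C7 from the exo face because the endo face lies over the C2–C3–C4 bridge, which sets C7 with hydrogen exo and the new CH2 endo and trans to the axial C8 side chain, and the vinyl bromide then completes the prenyl group.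

Step 15
Reactants: 27 3,4-dihydroxybenzoic acid
Product: 28 tert-butyldimethylsilyl 3,4-bis(tert-butyldimethylsilyloxy)benzoate
Conditions: t-BuMe2SiCl, imidazole, DMF, rt
Reagents that add atoms: tert-butylchlorodimethylsilane, CC(C)(C)[Si](C)(C)Cl
Why: Imidazole-promoted silylation of both phenols and the carboxylic acid in one operation.

Step 16
Reactants: 28 the tris-silyl compound
Product: 29 3,4-bis(tert-butyldimethylsilyloxy)benzoyl chloride
Conditions: (COCl)2, DMF (cat.), CH2Cl2, 0 °C to rt
Reagents that add atoms: oxalyl chloride, O=C(Cl)C(Cl)=O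
Why: Direct conversion of a silyl ester into the acid chloride by the Vilsmeier chloride formed from oxalyl chloride and DMF, which works without free acid and should leave the aryl silyl ethers in place.

Step 17
Reactants: 26 the O-methyl core; 29 the acid chloride
Product: 31 the 3-[3,4-bis(tert-butyldimethylsilyloxy)benzoyl] derivative of 26, via C3-lithio enone 30 (not isolated)
Conditions: lithium 2,2,6,6-tetramethylpiperidide, THF, −78 °C; then 29, −78 °C to −40 °C
Reagents that add atoms: none
Why: α-Lithiation of the vinylogous ester at C3, the only acidic C–H left now that both bridgeheads are quaternary, followed by C-acylation with the acid chloride.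

Step 18
Reactants: 31 the protected O-methyl target
Product: 33 target CNP0108469.1, via O-methyl catechol 32 (not isolated)
Conditions: LiOH, 1,4-dioxane/H2O (degassed, Ar), rt to 90 °C; then aq. HCl
Reagents that add atoms: lithium hydroxide, [Li+].[OH-]
Why: Hydroxide first cleaves the two aryl silyl ethers and then adds to C4 of the doubly activated β-methoxy enone and expels methoxide (addition–elimination), the product being held as the delocalised triketone enolate, which should protect it from retro-Claisen cleavage, and no stereocentre is touched.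

Compound list
1 | nerol, (2Z)-3,7-dimethylocta-2,6-dien-1-ol | CC(C)=CCC/C(C)=C\CO | starting material
2 | (2R,3S)-2,3-epoxynerol | CC(C)=CCC[C@]1(C)O[C@@H]1CO | intermediate
3 | (2R,3S)-2,3-epoxyneryl methanesulfonate | CC(C)=CCC[C@]1(C)O[C@@H]1COS(C)(=O)=O | intermediate
4 | (2S,3S)-1-bromo-2,3-epoxy-3,7-dimethyloct-6-ene | CC(C)=CCC[C@]1(C)O[C@@H]1CBr | intermediate
5 | 1,5-dimethoxycyclohexa-1,4-diene | COC1=CCC=C(OC)C1 | starting material
6 | prenyl bromide, 1-bromo-3-methylbut-2-ene | CC(C)=CCBr | starting material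
7 | 6-lithio-1,5-dimethoxycyclohexa-1,4-diene | COC1=CCC=C(OC)C1[Li] | intermediate
8 | 1,5-dimethoxy-6-(3-methylbut-2-enyl)cyclohexa-1,4-diene | COC1=CCC=C(OC)C1CC=C(C)C | intermediate
9 | 6-lithio-1,5-dimethoxy-6-(3-methylbut-2-enyl)cyclohexa-1,4-diene | COC1=CCC=C(OC)C1([Li])CC=C(C)C | intermediate
10 | 1,5-dimethoxy-6-(3-methylbut-2-enyl)-6-{[(2R,3S)-3-methyl-3-(4-methylpent-3-enyl)oxiran-2-yl]methyl}cyclohexa-1,4-diene | COC1=CCC=C(OC)C1(CC=C(C)C)C[C@H]2O[C@@]2(C)CCC=C(C)C | intermediate
11 | ring-B-closed C9 methoxy-oxocarbenium triflate with exo C7 trimethylsilyloxy group | COC1=CC[C@H]2[C@](C)(CCC=C(C)C)[C@H](O[Si](C)(C)C)C[C@]1(CC=C(C)C)C2=[O+]C.[O-]S(=O)(=O)C(F)(F)F | intermediate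
12 | 4,9-dimethoxy-8-methyl-8-(4-methylpent-3-enyl)-5-(3-methylbut-2-enyl)-7,9-epoxybicyclo[3.3.1]non-3-ene, exo C7–O–C9 bridge | COC1=CC[C@H]2[C@](C)(CCC=C(C)C)[C@H]3C[C@]1(CC=C(C)C)[C@]2(OC)O3 | intermediate
13 | 4,9-dimethoxy-8-methyl-8-(4-methylpent-3-enyl)-5-(3-methylbut-2-enyl)-7,9-epoxybicyclo[3.3.1]non-3-en-2-one | COC1=CC(=O)[C@H]2[C@](C)(CCC=C(C)C)[C@H]3C[C@]1(CC=C(C)C)[C@]2(OC)O3 | intermediate
14 | 7-exo dimethylborinate of 15 | CC(C)=CCC[C@]1(C)[C@H](OB(C)C)C[C@]2(CC=C(C)C)C(=O)[C@H]1C(=O)C=C2OC | intermediate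
15 | 7-exo-hydroxy-4-methoxy-8-methyl-8-(4-methylpent-3-enyl)-5-(3-methylbut-2-enyl)bicyclo[3.3.1]non-3-ene-2,9-dione | CC(C)=CCC[C@]1(C)[C@H](O)C[C@]2(CC=C(C)C)C(=O)[C@H]1C(=O)C=C2OC | intermediate
16 | 7-exo triethylsilyl ether of 15 | CC(C)=CCC[C@]1(C)[C@H](O[Si](CC)(CC)CC)C[C@]2(CC=C(C)C)C(=O)[C@H]1C(=O)C=C2OC | intermediate
17 | 3-lithio derivative of 16 | CC(C)=CCC[C@]1(C)[C@H](O[Si](CC)(CC)CC)C[C@]2(CC=C(C)C)C(=O)[C@H]1C(=O)C([Li])=C2OC | intermediate
18 | 3-trimethylsilyl derivative of 16 | CC(C)=CCC[C@]1(C)[C@H](O[Si](CC)(CC)CC)C[C@]2(CC=C(C)C)C(=O)[C@H]1C(=O)C([Si](C)(C)C)=C2OC | intermediate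
19 | 1-lithio derivative of 18 | CC(C)=CCC[C@]1(C)[C@H](O[Si](CC)(CC)CC)C[C@]2(CC=C(C)C)C(=O)[C@@]1([Li])C(=O)C([Si](C)(C)C)=C2OC | intermediate
20 | 1-(3-methylbut-2-enyl) derivative of 18 | CC(C)=CCC[C@]1(C)[C@H](O[Si](CC)(CC)CC)C[C@]2(CC=C(C)C)C(=O)[C@@]1(CC=C(C)C)C(=O)C([Si](C)(C)C)=C2OC | intermediate
21 | 7-exo-hydroxy-4-methoxy-8-methyl-8-(4-methylpent-3-enyl)-1,5-bis(3-methylbut-2-enyl)bicyclo[3.3.1]non-3-ene-2,9-dione | CC(C)=CCC[C@]1(C)[C@H](O)C[C@]2(CC=C(C)C)C(=O)[C@@]1(CC=C(C)C)C(=O)C=C2OC | intermediate
22 | 4-methoxy-8-methyl-8-(4-methylpent-3-enyl)-1,5-bis(3-methylbut-2-enyl)bicyclo[3.3.1]non-3-ene-2,7,9-trione | CC(C)=CCC[C@]1(C)C(=O)C[C@]2(CC=C(C)C)C(=O)[C@@]1(CC=C(C)C)C(=O)C=C2OC | intermediate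
23 | 4-methoxy-8-methyl-7-methylidene-8-(4-methylpent-3-enyl)-1,5-bis(3-methylbut-2-enyl)bicyclo[3.3.1]non-3-ene-2,9-dione | CC(C)=CCC[C@]1(C)C(=C)C[C@]2(CC=C(C)C)C(=O)[C@@]1(CC=C(C)C)C(=O)C=C2OC | intermediate
24 | 1-bromo-2-methylprop-1-ene | CC(C)=CBr | starting material
25 | 7-endo-(9-borabicyclo[3.3.1]nonan-9-ylmethyl) adduct of 23 | CC(C)=CCC[C@]1(C)[C@@H](CB3C4CCCC3CCC4)C[C@]2(CC=C(C)C)C(=O)[C@@]1(CC=C(C)C)C(=O)C=C2OC | intermediate
26 | 4-methoxy-8-methyl-8-(4-methylpent-3-enyl)-1,5,7-tris(3-methylbut-2-enyl)bicyclo[3.3.1]non-3-ene-2,9-dione, C7 prenyl endo | CC(C)=CCC[C@]1(C)[C@@H](CC=C(C)C)C[C@]2(CC=C(C)C)C(=O)[C@@]1(CC=C(C)C)C(=O)C=C2OC | intermediate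
27 | 3,4-dihydroxybenzoic acid | O=C(O)c1ccc(O)c(O)c1 | starting material
28 | tert-butyldimethylsilyl 3,4-bis(tert-butyldimethylsilyloxy)benzoate | O=C(O[Si](C)(C)C(C)(C)C)c1ccc(O[Si](C)(C)C(C)(C)C)c(O[Si](C)(C)C(C)(C)C)c1 | intermediate
29 | 3,4-bis(tert-butyldimethylsilyloxy)benzoyl chloride | O=C(Cl)c1ccc(O[Si](C)(C)C(C)(C)C)c(O[Si](C)(C)C(C)(C)C)c1 | intermediate
30 | 3-lithio derivative of 26 | CC(C)=CCC[C@]1(C)[C@@H](CC=C(C)C)C[C@]2(CC=C(C)C)C(=O)[C@@]1(CC=C(C)C)C(=O)C([Li])=C2OC | intermediate
31 | 3-[3,4-bis(tert-butyldimethylsilyloxy)benzoyl] derivative of 26 | CC(C)=CCC[C@]1(C)[C@@H](CC=C(C)C)C[C@]2(CC=C(C)C)C(=O)[C@@]1(CC=C(C)C)C(=O)C(C(=O)c1ccc(O[Si](C)(C)C(C)(C)C)c(O[Si](C)(C)C(C)(C)C)c1)=C2OC | intermediate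
32 | 3-(3,4-dihydroxybenzoyl) derivative of 26, the O-methyl ether of the target (lithium catecholate in the flask) | CC(C)=CCC[C@]1(C)[C@@H](CC=C(C)C)C[C@]2(CC=C(C)C)C(=O)[C@@]1(CC=C(C)C)C(=O)C(C(=O)c1ccc(O)c(O)c1)=C2OC | intermediate
33 | CNP0108469.1; C1 S, C5 S, C7 S, C8 R in the core numbering for the tautomer drawn | CC(C)=CCC[C@]1(C)[C@@H](CC=C(C)C)C[C@]2(CC=C(C)C)C(=O)[C@@]1(CC=C(C)C)C(=O)C(C(=O)c1ccc(O)c(O)c1)=C2O | target

Total step count: 18 steps (one-pot sequences counted once).
Longest linear sequence: 15 steps, from nerol (steps 1, 2, 4 to 14, 17, 18).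

Steps most likely to fail

Step 5. Once the C1–C8 bond has formed, the axial C8 side chain of the Z series lies 1,3-diaxial to the C9 oxocarbenium. Its trisubstituted alkene may therefore add to C9 (a Prins-type closure) before ring B has flipped to bring the C7 silyloxy group over C9, and selection between the two enol ethers through the chair may also erode. The fallback sets out from 8 and comes back at 12. It runs the cascade with a side chain that ends in a monosubstituted alkene, a much poorer cation trap, and adds the two methyl groups afterwards. Hex-5-en-1-yne F1 would be deprotonated with n-BuLi and acylated with ethyl chloroformate to ethyl hept-6-en-2-ynoate F2. Me2CuLi at −78 °C should add syn to give ethyl (2Z)-3-methylhepta-2,6-dienoate F3, and i-Bu2AlH should reduce it to (2Z)-3-methylhepta-2,6-dien-1-ol F4. Epoxidation under the conditions of step 1 should give (2R,3S)-2,3-epoxy-3-methylhept-6-en-1-ol F5, and CBr4 with PPh3 the bromide (2S,3S)-1-bromo-2,3-epoxy-3-methylhept-6-ene F6. Alkylation of lithiated 8 as in step 4 should give the but-3-enyl analogue of 10 F7, and the conditions of step 5 the but-3-enyl analogue of 12 F8. Cross-metathesis with 2-methyl-2-butene (second-generation Hoveyda–Grubbs catalyst) would then turn the but-3-enyl group into the 4-methylpent-3-enyl group, which is compound 12.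

Step 10. The hindered bridgehead carbanion next to quaternary C8 may form the C–C bond slowly, so that proton return, SN2′ attack on the allylic bromide and silyl migration compete. The fallback sets out from 18 and comes back at 20. The same anion would be quenched with iodine, a small and fast electrophile, to give the C1 iodide F9. Keck radical allylation (Bu3SnCH2CH=CH2 in large excess, Et3B, air, benzene) should give the C1 allyl compound F10; the excess stannane is meant to outrun 5-exo closure of the bridgehead radical onto the C8 side chain. Cross-metathesis with 2-methyl-2-butene (second-generation Hoveyda–Grubbs catalyst) would give 20.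

Step 14. Transmetalation of the β-branched alkylborane next to quaternary C8 may stall, leaving protodeboronation and attack of the aqueous base on the 1,3-diketone to compete. In the one-pot form, any borane addition from the endo face would also go unnoticed. The fallback sets out from 23 and comes back at 26. Borane 25 would be oxidised with NaBO3·4H2O to the 7-endo hydroxymethyl compound F11, where the C7 configuration can be checked and a minor epimer removed. I2, PPh3 and imidazole should give the 7-endo iodomethyl compound F12. A nickel-catalysed reductive cross-electrophile coupling with 24 (NiBr2(dme), 4,4′-di-tert-butyl-2,2′-bipyridine, Mn, NaI, DMA) would then give 26.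

Further compounds
F1 | step 5 | hex-5-en-1-yne | C=CCCC#C
F2 | step 5 | ethyl hept-6-en-2-ynoate | C=CCCC#CC(=O)OCC
F3 | step 5 | ethyl (2Z)-3-methylhepta-2,6-dienoate | C=CCC/C(C)=C\C(=O)OCC
F4 | step 5 | (2Z)-3-methylhepta-2,6-dien-1-ol | C=CCC/C(C)=C\CO
F5 | step 5 | (2R,3S)-2,3-epoxy-3-methylhept-6-en-1-ol | C=CCC[C@]1(C)O[C@@H]1CO
F6 | step 5 | (2S,3S)-1-bromo-2,3-epoxy-3-methylhept-6-ene | C=CCC[C@]1(C)O[C@@H]1CBr
F7 | step 5 | 6-{[(2R,3S)-3-(but-3-enyl)-3-methyloxiran-2-yl]methyl}-1,5-dimethoxy-6-(3-methylbut-2-enyl)cyclohexa-1,4-diene | COC1=CCC=C(OC)C1(CC=C(C)C)C[C@H]2O[C@@]2(C)CCC=C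
F8 | step 5 | 8-(but-3-enyl)-4,9-dimethoxy-8-methyl-5-(3-methylbut-2-enyl)-7,9-epoxybicyclo[3.3.1]non-3-ene, exo C7–O–C9 bridge | COC1=CC[C@H]2[C@](C)(CCC=C)[C@H]3C[C@]1(CC=C(C)C)[C@]2(OC)O3
F9 | step 10 | 1-iodo derivative of 18 | CC(C)=CCC[C@]1(C)[C@H](O[Si](CC)(CC)CC)C[C@]2(CC=C(C)C)C(=O)[C@@]1(I)C(=O)C([Si](C)(C)C)=C2OC
F10 | step 10 | 1-allyl derivative of 18 | CC(C)=CCC[C@]1(C)[C@H](O[Si](CC)(CC)CC)C[C@]2(CC=C(C)C)C(=O)[C@@]1(CC=C)C(=O)C([Si](C)(C)C)=C2OC
F11 | step 14 | 7-endo-hydroxymethyl-4-methoxy-8-methyl-8-(4-methylpent-3-enyl)-1,5-bis(3-methylbut-2-enyl)bicyclo[3.3.1]non-3-ene-2,9-dione | CC(C)=CCC[C@]1(C)[C@@H](CO)C[C@]2(CC=C(C)C)C(=O)[C@@]1(CC=C(C)C)C(=O)C=C2OC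
F12 | step 14 | 7-endo-iodomethyl-4-methoxy-8-methyl-8-(4-methylpent-3-enyl)-1,5-bis(3-methylbut-2-enyl)bicyclo[3.3.1]non-3-ene-2,9-dione | CC(C)=CCC[C@]1(C)[C@@H](CI)C[C@]2(CC=C(C)C)C(=O)[C@@]1(CC=C(C)C)C(=O)C=C2OC
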